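**Retrosynthetic overview**
1. C-12–C-13 is cut last: the target comes from a C1–C12 triacetoxy aldehyde and a reversed-polarity C4 unit, the carbonyl carbon of methyl vinyl ketone made nucleophilic as an (E)-γ-acetoxy-γ-methylallylboronate. Allyl transfer sets C-12 and C-13; the acetyl group then shifts from O-13 to O-12.
2. The aldehyde comes from an amide. The 6β- and 8α-oxygens come from a 7-en-6-one (α-epoxidation, reductive opening, α-face hydride), and the enone from a Δ7 alkene by allylic oxidation.
3. The C-20 oxygen comes from 1,5-hydrogen transfer to an 8β-alkoxyl radical in the 8-epi series; the resulting 8β,20-ether is opened to the 20-acetate and the Δ7 alkene.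
4. Rings: carbocycles A and B are taken intact from (+)-sclareolide. The lactone is opened in step 2, an oxolane is made in step 3 and opened in step 4, and an oxirane is made in step 6 and opened in step 7.

Assumption: labdane numbering and α/β descriptors are used for all ring compounds (C-17 = methyl on C-8; C-20 = carbon on C-10; C-11 and C-12 = side chain on C-9; β = the face of C-20).

**Route**

Step 1
Reactants: 1 (+)-sclareolide
Product: 2 epi-lactone (8-epi-sclareolide; cis-fused γ-lactone with 8β-O and 8α-CH3)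
Conditions: conc. H2SO4, HCO2H, 25 °C
Reagents that add atoms: none
Why: Acid-mediated SN1 ionisation of the tertiary C-8–O bond and re-closure under thermodynamic control (lactone epimerisation) gives the more stable cis-fused lactone, so C-8 is set by product stability with O-8 axial (β) and C-17 equatorial.

Step 2
Reactants: 2 epi-lactone
Product: 3 hydroxy amide (8β-hydroxy-N,N-dimethyl-13,14,15,16-tetranorlabdan-12-amide; axial 8β-OH)
Conditions: Me2NH·HCl, AlMe3, CH2Cl2, 0 → 40 °C; Rochelle salt work-up
Reagents that add atoms: dimethylamine (used as its hydrochloride), CNC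
Why: Weinreb-type aminolysis of the lactone with the aluminium amide opens the ring without touching a stereocentre, frees the axial 8β-hydroxyl, and leaves at C-12 a carbonyl with no abstractable δ-hydrogen that can later be reduced to the aldehyde.

Step 3
Reactants: 3 hydroxy amide
Product: 6 cyclic ether (8β,20-epoxy-N,N-dimethyl-13,14,15,16-tetranorlabdan-12-amide), via hypoiodite 4 (not isolated), via iodo alcohol 5 (not isolated)
Conditions: PhI(OAc)2, I2, cyclohexane–CH2Cl2, hν (tungsten lamp), 25 °C
Reagents that add atoms: none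
Why: Suárez hypoiodite reaction, in which the 8β-alkoxyl radical is 1,3-diaxial to C-20 only (C-17 is geminal, C-19 is out of reach, H-6β would need a 1,4-shift), so 1,5-hydrogen transfer, iodination and ring closure functionalise C-20 alone.

Step 4
Reactants: 6 cyclic ether
Product: 7 alkene acetate (20-acetoxy-N,N-dimethyl-13,14,15,16-tetranorlabd-7-en-12-amide)
Conditions: Ac2O, BF3·OEt2 (2.5 equiv), CH2Cl2, −30 °C
Reagents that add atoms: acetic anhydride, CC(=O)OC(C)=O
Why: Acylative ether cleavage (Ac2O with a Lewis acid): O-acetylation and SN1 ionisation at tertiary C-8 leave the primary C-20 acetate, and E1 loss of the axial H-7α gives mainly the Δ7 alkene, with the amide masked as its BF3 complex and the minor Δ8(17) and Δ8 isomers removed on AgNO3-impregnated silica.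

Step 5
Reactants: 7 alkene acetate
Product: 8 enone (20-acetoxy-N,N-dimethyl-6-oxo-13,14,15,16-tetranorlabd-7-en-12-amide)
Conditions: CrO3, 3,5-dimethylpyrazole, CH2Cl2, −20 °C
Reagents that add atoms: chromium trioxide, O=[Cr](=O)=O
Why: Allylic oxidation with the hexavalent chromium–dimethylpyrazole complex (Salmond conditions) oxidises the only allylic methylene, C-6, to the 7-en-6-one without touching a stereocentre.

Step 6
Reactants: 8 enone
Product: 9 epoxy ketone (20-acetoxy-7α,8α-epoxy-N,N-dimethyl-6-oxo-13,14,15,16-tetranorlabdan-12-amide)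
Conditions: t-BuOOH, DBU, CH2Cl2, 25 °C
Reagents that add atoms: tert-butyl hydroperoxide, CC(C)(C)OO
Why: Weitz–Scheffer nucleophilic epoxidation, in which the peroxide anion adds to C-8 from the α face because the axial C-20 acetoxymethyl group blocks the β face, giving the 7α,8α-epoxide with C-17 β, which is the C-8 configuration of the target.

Step 7
Reactants: 9 epoxy ketone
Product: 11 diol (20-acetoxy-6β,8α-dihydroxy-N,N-dimethyl-13,14,15,16-tetranorlabdan-12-amide), via hydroxy ketone 10 (not isolated)
Conditions: SmI2, THF–MeOH, −78 °C; then NaBH4, MeOH, 0 °C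
Reagents that add atoms: none
Why: Divalent samarium cleaves the C-7–O bond next to the ketone (Molander reduction of α,β-epoxy ketones) with retention at C-8, and borohydride then attacks the 6-ketone from the open α face (the β face is screened by C-17, C-19 and C-20), setting the axial 6β-hydroxyl.

Step 8
Reactants: 11 diol
Product: 12 triacetate amide (6β,8α,20-triacetoxy-N,N-dimethyl-13,14,15,16-tetranorlabdan-12-amide)
Conditions: Ac2O, DMAP, Et3N, 50 °C
Reagents that add atoms: acetic anhydride, CC(=O)OC(C)=O
Why: DMAP-catalysed (Steglich-type) acylation under forcing conditions esterifies both the hindered secondary 6β-hydroxyl and the tertiary 8α-hydroxyl with no change at any stereocentre.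

Step 9
Reactants: 12 triacetate amide
Product: 13 aldehyde (6β,8α,20-triacetoxy-13,14,15,16-tetranorlabdan-12-al)
Conditions: Cp2Zr(H)Cl (1.5 equiv), THF, 25 °C; aqueous work-up
Reagents that add atoms: none
Why: The Schwartz reagent hydrozirconates the tertiary amide to a zirconated hemiaminal that collapses to the aldehyde on work-up (Georg amide-to-aldehyde reduction), a reaction known to spare ester groups.

Step 10
Reactants: 14 methyl vinyl ketone (but-3-en-2-one)
Product: 15 dienyl acetate (buta-1,3-dien-2-yl acetate)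
Conditions: isopropenyl acetate, p-toluenesulfonic acid (cat.), hydroquinone, 95 °C, acetone distilled off
Reagents that add atoms: isopropenyl acetate, CC(=C)OC(C)=O
Why: Acid-catalysed enol ester exchange traps the only possible enol of the ketone as its acetate and is driven by removal of acetone.

Step 11
Reactants: 15 dienyl acetate
Product: 16 allylboronate ((E)-4-(4,4,5,5-tetramethyl-1,3,2-dioxaborolan-2-yl)but-2-en-2-yl acetate; OAc trans and CH3 cis to CH2B)
Conditions: HBpin, FeCl2(L) (4 mol %; L = N-(2,6-diisopropylphenyl)-1-(pyridin-2-yl)methanimine), Mg (10 mol %), Et2O, 23 °C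
Reagents that add atoms: pinacolborane, CC1(C)OBOC1(C)C
Why: Proposed new method: iron-catalysed 1,4-hydroboration of a 2-acyloxy diene, in which the s-cis diene bound to low-valent iron takes hydrogen at C-1 and boron at C-4 so that the new methyl ends up cis and the acetoxy group trans to CH2B; the closest known reaction is the Ritter iron-catalysed 1,4-hydroboration of 2-substituted dienes (myrcene to (E)-geranyl pinacolboronate).

Step 12
Reactants: 13 aldehyde; 16 allylboronate
Product: 19 target ((12R,13S)-6β,8α,12,20-tetraacetoxylabd-14-en-13-ol), via borate ester 17 (not isolated), via tertiary acetate 18 (not isolated)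
Conditions: (S)-3,3′-bis(2,4,6-triisopropylphenyl)-1,1′-binaphthyl-2,2′-diyl hydrogen phosphate (10 mol %), 4 Å MS, toluene, 0 → 25 °C; aq. NaHCO3; then DBU (20 mol %), CH2Cl2, 25 °C
Reagents that add atoms: none
Why: Proposed new method: chiral-phosphoric-acid-catalysed allylboration with a γ-acetoxy-γ-methylallylboronate, in which the former ketone carbon of methyl vinyl ketone attacks the aldehyde carbon as an α-oxyallyl anion (a reversed-polarity, acyl-anion-type carbon at the carbinol level) through a closed chair transition state that places the (E)-acetoxy group equatorial and the (Z)-methyl axial (12,13-anti oxygens), the (S)-acid directs attack to the Si face (12R, hence 13S; the (R)-acid is known to deliver to the Re face), and base-catalysed 1,2-acyl shift then moves the acetyl from tertiary O-13 to the less hindered O-12; the closest known reactions are Antilla-type acid-catalysed allyl- and crotylboration, anti-selective γ-alkoxyallylboration and Lombardo–Trombini acyloxyallylation.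

**Compound list**
1 | (+)-sclareolide | O=C1C[C@@H]2[C@@]3(C)CCCC(C)(C)[C@@H]3CC[C@@]2(C)O1 | starting material
2 | 8-epi-sclareolide (cis-lactone, 8β-O) | O=C1C[C@@H]2[C@@]3(C)CCCC(C)(C)[C@@H]3CC[C@]2(C)O1 | intermediate
3 | 8β-hydroxy-N,N-dimethyl-13,14,15,16-tetranorlabdan-12-amide | CN(C)C(=O)C[C@@H]1[C@@]2(C)CCCC(C)(C)[C@@H]2CC[C@]1(C)O | intermediate
4 | 8β-hypoiodite of 3 | CN(C)C(=O)C[C@@H]1[C@@]2(C)CCCC(C)(C)[C@@H]2CC[C@]1(C)OI | intermediate
5 | 8β-hydroxy-20-iodo-N,N-dimethyl-13,14,15,16-tetranorlabdan-12-amide | CN(C)C(=O)C[C@@H]1[C@@]2(CI)CCCC(C)(C)[C@@H]2CC[C@]1(C)O | intermediate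
6 | 8β,20-epoxy-N,N-dimethyl-13,14,15,16-tetranorlabdan-12-amide | CN(C)C(=O)C[C@@H]1[C@@]23CCCC(C)(C)[C@@H]2CC[C@]1(C)OC3 | intermediate
7 | 20-acetoxy-N,N-dimethyl-13,14,15,16-tetranorlabd-7-en-12-amide | CN(C)C(=O)C[C@@H]1[C@@]2(COC(C)=O)CCCC(C)(C)[C@@H]2CC=C1C | intermediate
8 | 20-acetoxy-N,N-dimethyl-6-oxo-13,14,15,16-tetranorlabd-7-en-12-amide | CN(C)C(=O)C[C@@H]1[C@@]2(COC(C)=O)CCCC(C)(C)[C@@H]2C(=O)C=C1C | intermediate
9 | 20-acetoxy-7α,8α-epoxy-N,N-dimethyl-6-oxo-13,14,15,16-tetranorlabdan-12-amide | CN(C)C(=O)C[C@@H]1[C@@]2(COC(C)=O)CCCC(C)(C)[C@@H]2C(=O)[C@H]3O[C@@]13C | intermediate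
10 | 20-acetoxy-8α-hydroxy-N,N-dimethyl-6-oxo-13,14,15,16-tetranorlabdan-12-amide | CN(C)C(=O)C[C@@H]1[C@@]2(COC(C)=O)CCCC(C)(C)[C@@H]2C(=O)C[C@@]1(C)O | intermediate
11 | 20-acetoxy-6β,8α-dihydroxy-N,N-dimethyl-13,14,15,16-tetranorlabdan-12-amide | CN(C)C(=O)C[C@@H]1[C@@]2(COC(C)=O)CCCC(C)(C)[C@@H]2[C@H](O)C[C@@]1(C)O | intermediate
12 | 6β,8α,20-triacetoxy-N,N-dimethyl-13,14,15,16-tetranorlabdan-12-amide | CN(C)C(=O)C[C@@H]1[C@@]2(COC(C)=O)CCCC(C)(C)[C@@H]2[C@H](OC(C)=O)C[C@@]1(C)OC(C)=O | intermediate
13 | 6β,8α,20-triacetoxy-13,14,15,16-tetranorlabdan-12-al | O=CC[C@@H]1[C@@]2(COC(C)=O)CCCC(C)(C)[C@@H]2[C@H](OC(C)=O)C[C@@]1(C)OC(C)=O | intermediate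
14 | methyl vinyl ketone | CC(=O)C=C | starting material
15 | buta-1,3-dien-2-yl acetate | C=CC(=C)OC(C)=O | intermediate
16 | (E)-4-(4,4,5,5-tetramethyl-1,3,2-dioxaborolan-2-yl)but-2-en-2-yl acetate | CC(=O)O/C(C)=C/CB1OC(C)(C)C(C)(C)O1 | intermediate
17 | O-12 pinacol borate of (12R,13S)-6β,8α,13,20-tetraacetoxylabd-14-en-12-ol | C=C[C@](C)(OC(C)=O)[C@@H](C[C@@H]1[C@@]2(COC(C)=O)CCCC(C)(C)[C@@H]2[C@H](OC(C)=O)C[C@@]1(C)OC(C)=O)OB1OC(C)(C)C(C)(C)O1 | intermediate
18 | (12R,13S)-6β,8α,13,20-tetraacetoxylabd-14-en-12-ol | C=C[C@](C)(OC(C)=O)[C@@H](C[C@@H]1[C@@]2(COC(C)=O)CCCC(C)(C)[C@@H]2[C@H](OC(C)=O)C[C@@]1(C)OC(C)=O)O | intermediate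
19 | (12R,13S)-6β,8α,12,20-tetraacetoxylabd-14-en-13-ol (CNP0136817.1) | C=C[C@](C)(O)[C@@H](C[C@@H]1[C@@]2(COC(C)=O)CCCC(C)(C)[C@@H]2[C@H](OC(C)=O)C[C@@]1(C)OC(C)=O)OC(C)=O | target

**Step count and risks**

Total steps: 12. Longest linear sequence: 10 (steps 1–9 and 12).

Most likely to fail, step 4. The cation at C-8 can also lose a proton from C-17 or C-9, be trapped by the amide oxygen as a lactone, or rearrange. The fallback sets out from 3 and comes back at 7; it oxidises C-20 without consuming the 8β-hydroxyl and makes the alkene by syn-elimination instead of ionisation. Compound 3 is converted with NOCl/pyridine into the nitrite ester F1. Barton photolysis (hν, benzene) gives the 20-aldoxime F2 with the 8β-hydroxyl intact. Deoximation with TiCl3/NH4OAc gives the aldehyde as its 8β,20-hemiacetal F3, and NaBH4 gives the 8β,20-diol F4. Ac2O/pyridine acetylates only the primary hydroxyl to give the monoacetate F5. The Burgess reagent then removes the axial tertiary 8β-hydroxyl by syn-elimination, for which only H-7β and the C-17 hydrogens are cis, so the tetrasubstituted alkene cannot form; this gives 7.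

Second, step 11. The regiochemistry of hydroboration and the survival of the enol acetate under low-valent iron are unproven for an acyloxy diene.

Third, step 12. The acetoxy-substituted allylboronate may react slowly, and the chiral acid may give insufficient face selectivity with this unbranched aldehyde. The fallback sets out from 13 and 14 and comes back at 18; it keeps the same reversed-polarity bond construction but uses a Barbier-type acyloxyallylindium instead of a preformed boronate. Acetyl bromide adds to 14 (ZnCl2 cat.) to give 4-bromobut-2-en-2-yl acetate F6. Indium powder with 13 and F6 in THF–H2O at 25 °C gives 18 together with its 12,13-diastereomers, because face and geometry control are weaker. DBU then gives 19 as in step 12, and the isomers are separated by HPLC.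

**Further compounds**
F1 | step 4 | 8β-nitrite ester of 3 | CN(C)C(=O)C[C@@H]1[C@@]2(C)CCCC(C)(C)[C@@H]2CC[C@]1(C)ON=O
F2 | step 4 | 8β-hydroxy-N,N-dimethyl-20-oxo-13,14,15,16-tetranorlabdan-12-amide (E)-oxime | CN(C)C(=O)C[C@@H]1[C@@]2(/C=N/O)CCCC(C)(C)[C@@H]2CC[C@]1(C)O
F3 | step 4 | 8β,20-epoxy-20-hydroxy-N,N-dimethyl-13,14,15,16-tetranorlabdan-12-amide (hemiacetal, anomer mixture) | CN(C)C(=O)C[C@@H]1[C@@]23CCCC(C)(C)[C@@H]2CC[C@]1(C)OC3O
F4 | step 4 | 8β,20-dihydroxy-N,N-dimethyl-13,14,15,16-tetranorlabdan-12-amide | CN(C)C(=O)C[C@@H]1[C@@]2(CO)CCCC(C)(C)[C@@H]2CC[C@]1(C)O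
F5 | step 4 | 20-acetoxy-8β-hydroxy-N,N-dimethyl-13,14,15,16-tetranorlabdan-12-amide | CN(C)C(=O)C[C@@H]1[C@@]2(COC(C)=O)CCCC(C)(C)[C@@H]2CC[C@]1(C)O
F6 | step 12 | 4-bromobut-2-en-2-yl acetate (E/Z mixture) | CC(=O)OC(C)=CCBr
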